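## The problem

Albanin A is an achiral flavone. A 5,7-dihydroxylated benzo ring (ring A) is fused through C4a–C8a to a γ-pyranone (ring C), which carries a 2,4-dihydroxyphenyl group (ring B) at C2 and a 3-methylbut-2-enyl chain at C3. There is no stereocentre, so the difficulties are regiochemical and chemoselective only. Ring C is fully substituted, and the prenyl group must sit on C3 and not on C6 or C8, the most nucleophilic carbons of a finished 5,7-dihydroxyflavone. The side chain is therefore best attached before the pyranone exists. The trisubstituted alkene is the fragile group: Brønsted and Lewis acids protonate it (hydration, HX addition, capture by a neighbouring oxygen) and hydrogen on palladium saturates it, so BBr3-type ether cleavage and hydrogenation under H2 gas are excluded at the end. The 2'-hydroxyl lies ortho to the carbon that becomes C2 and would lactonise onto any ester placed at the future C4, so ring B must stay masked until ring C is closed. The enabling feature is that ring A is a phloroglucinol nucleus: its three ring carbons are equivalent candidates for C4a, and either hydroxyl flanking the chosen carbon can become O1. C4–C4a and O1–C2 can therefore be formed on free phloroglucinol without protection or regiocontrol.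

## Retrosynthesis

**Unmasking ring B (11 from 10).** The last operation is cleavage of the two O–CH2Ph bonds of chromone 10 to give Albanin A 11. Benzyl is preferred to its neighbours for the following reasons.
- Methyl ethers would have to leave by two SN2 demethylations on a ring B that becomes a phenoxide after the first, in a molecule already carrying the 5,7-diphenoxide.
- Acetal groups such as methoxymethyl come off easily but are liable to exchange onto phloroglucinol in a hot phenolic melt.
- A benzyl ether is inert to neutral heat and leaves under neutral reductive conditions.

The forward step must cleave two aryl benzyl ethers faster than it touches the trisubstituted alkene.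

**Pyranone annulation (10 from 6 and 7).** Ring C is opened at C4–C4a and O1–C2, giving phloroglucinol 7 and the α-prenyl aroylacetate 6. On the way forward the step passes through acylketene 8 and the C-acylphloroglucinol diketone 9.
- The neighbouring cut at C2–C3 and O1–C2 (a Baker–Venkataraman sequence) would need a selectively protected phloracetophenone, an aroyl chloride, separate prenylation of a diketone and a cyclodehydration.
- Prenylating a finished flavone at C3 would have to compete with C6 and C8.
- The chosen cut uses the symmetry of 7, brings both ring A oxygens in for free and delivers the prenyl group already in place.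

The precursors are a commodity phenol and an acyclic keto ester. The forward reaction must acylate ring A through the ester carbon (chromone) and not attack the ketone (4-arylcoumarin), and ring B and the alkene must survive the melt.

**Prenylation (6 from 4 and 5).** The bond between the α-carbon of the keto ester (the future C3) and the prenyl CH2 is cut, giving aroylacetate 4 and prenyl bromide 5. The doubly activated methylene of 4 is the one position in the whole route where a prenyl group can be placed without any question of site. The forward step needs only C-monoalkylation at the primary terminus of the allylic bromide.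

**Claisen condensation (4 from 2 and 3).** The bond between the acetyl methyl carbon and the ester carbonyl (the future C3–C4) is cut, giving acetophenone 2 and diethyl carbonate 3. Against an aroyl chloride and malonate half-ester, this uses the cheapest acyl source and a ketone that is one step from a commodity phenol.

**Benzylation (2 from 1).** The two O–benzyl bonds of 2 are cut back to 2',4'-dihydroxyacetophenone 1 and benzyl bromide. The forward step only has to be forcing enough to etherify the hydrogen-bonded 2'-hydroxyl as well.

## Roads not taken

**Alternative 1:** Ring A is built last by cutting C4a–C5 and C8–C8a.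
- *Forward step.* The sulfinyl-activated double bond of pyranone A1 takes up the bis(silyloxy)diene A2. Loss of benzenesulfenic acid and methanol, then desilylation, should give the 5,7-dihydroxychromone A3.
- *Merits.* The cycloaddition runs far below the temperature of a melt. The diene polarity fixes the 5,7-oxygenation. Ring B can carry methoxymethyl ethers, which leave with dilute acid in methanol; this endgame is gentler than the one chosen here.
- *Weak points.* A1 is a fully substituted, unsymmetrical monocyclic pyranone with aryl, prenyl and sulfinyl groups at defined positions, and making it is longer than the whole chosen route. The sulfide-to-sulfoxide oxidation and the sulfenic acid released later both have to coexist with the prenyl alkene. Simple 4-pyranones are reluctant dienophiles.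
- *Comparison.* The route constructs atom by atom a ring that can be bought as 7. The chosen plan is harsher in its key step and in its deprotection, but it offers five steps from commodity chemicals and uses the symmetry of ring A.

**Alternative 2:** Ring B is built last by a Danheiser benzannulation, cutting C5'–C6', C2'–C3', C4'–C5' and C1'–C2'.
- *Forward step.* Wolff rearrangement of diazo enone A4 gives a chromonyl vinylketene. This adds to siloxyalkyne A5, and four-electron ring opening followed by six-electron closure should give the resorcinol monosilyl ether A6.
- *Merits.* The two ring B oxygens arrive differentiated, and the final deprotections (fluoride and mild acid) are unquestionably safe for the prenyl group. In this respect the route is better than the chosen one.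
- *Weak points.* Ring B is plain resorcinol, the cheapest part of the target. A4 presupposes a complete 3-prenylchromone carrying a diazo enone side chain at C2, many steps away. Carbene and ketene intermediates are generated next to a nucleophilic trisubstituted alkene (cyclopropanation, [2+2] addition). If the Wolff step is photochemical, the chromone chromophore competes for the light.
- *Comparison.* Against the cleaner endgame, the chosen plan has a several-fold shorter sequence and no high-energy intermediates near the alkene.

**Alternative 3:** Ring C is closed by cutting C3–C4 and O1–C8a.
- *Forward step.* The enolate of ring B ketone A7 is C-acylated by acid chloride A8, and the diketone enolate oxygen displaces an ortho fluoride in the same pot to give difluorochromone A9.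
- *Merits.* The chemistry is ionic, low-temperature, convergent and regiochemically unambiguous. The prenyl group is in place from the start and ring B can again carry methoxymethyl ethers. As a ring-forming event this step is probably more dependable than a 240 °C melt.
- *Weak points.* A9 has fluorine where the target needs the 5- and 7-hydroxyls. Two further substitutions by an oxygen nucleophile are required, the second on a ring already deactivated by the first alkoxy group. That nucleophile can also attack C2 and open the pyranone, and the new ethers then need their own alkene-compatible removal. C- versus O-acylation of the α-branched ketone enolate is a further uncertainty.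
- *Comparison.* The chosen plan accepts a harsher key step, but ring A arrives with both oxygens in place and unprotected, which saves at least three steps.

Key step: step 4

Remark on the chemistry: keto ester 6 has one stereocentre (its α-carbon). It is made and used as the racemate because that carbon becomes the sp2 carbon C3 in step 4. The target has no stereocentre.

## Route

Step 1
Reactants: 1 2',4'-dihydroxyacetophenone
Product: 2 1-[2,4-bis(benzyloxy)phenyl]ethanone
Conditions: BnBr (2.4 equiv), K2CO3 (3 equiv), DMF, 80 °C
Reagents that add atoms: benzyl bromide, BrCc1ccccc1
Why: Williamson ether synthesis; the 4'-phenoxide reacts readily and the chelated 2'-hydroxyl follows in hot DMF with excess bromide, while the methyl ketone is not alkylated by carbonate.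

Step 2
Reactants: 2 1-[2,4-bis(benzyloxy)phenyl]ethanone; 3 diethyl carbonate
Product: 4 ethyl 3-[2,4-bis(benzyloxy)phenyl]-3-oxopropanoate
Conditions: NaH (2.5 equiv), 3 (3 equiv), toluene, reflux; then 1 M HCl, 0 °C
Reagents that add atoms: none
Why: Crossed Claisen condensation of the ketone enolate with a non-enolisable carbonate, driven to completion by deprotonation of the β-keto ester formed; benzyl ethers are inert to NaH and ethoxide.

Step 3
Reactants: 4 ethyl 3-[2,4-bis(benzyloxy)phenyl]-3-oxopropanoate; 5 prenyl bromide (1-bromo-3-methylbut-2-ene)
Product: 6 ethyl 2-[2,4-bis(benzyloxy)benzoyl]-5-methylhex-4-enoate (racemic)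
Conditions: 5 (1.05 equiv), K2CO3 (1.5 equiv), acetone, reflux
Reagents that add atoms: none
Why: SN2 C-alkylation of a stabilised β-keto ester enolate by a primary allylic bromide; the monoalkylated product is less acidic and more hindered, which should hold the reaction at one prenyl group, and the new stereocentre is formed racemic and is lost in step 4.

Step 4
Reactants: 6 ethyl 2-[2,4-bis(benzyloxy)benzoyl]-5-methylhex-4-enoate; 7 phloroglucinol (benzene-1,3,5-triol, anhydrous)
Product: 10 2-[2,4-bis(benzyloxy)phenyl]-5,7-dihydroxy-3-(3-methylbut-2-enyl)chromen-4-one, via acylketene 8 (not isolated), via C-acylphloroglucinol diketone 9 (not isolated)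
Conditions: 7 (1.5 equiv), neat melt, 240 °C, Ar sweep, EtOH and H2O distilled out
Reagents that add atoms: none
Why: Mentzer pyrone synthesis, the thermal uncatalysed condensation of a phenol with a β-keto ester. Above about 200 °C the enol of 6 expels ethanol through a six-membered transition state to give acylketene 8, which acylates phloroglucinol at a ring carbon, directly or by O-acylation and a thermal Fries-type O-to-C shift, forming C4–C4a and giving diketone 9. Ring C then closes by 6-exo-trig addition of a flanking phenolic hydroxyl to the aryl ketone carbonyl and loss of water from the hemiketal, forming O1–C2, and removal of ethanol and water from the melt drives both stages. The closest known reaction type is the melt condensation of phloroglucinol with α-alkyl aroylacetates to give 3-alkyl-5,7-dihydroxyflavones. No stereocentre is created, and the racemic α-centre of 6 becomes the sp2 carbon C3. Regiochemistry on ring A does not arise because the three ring carbons of 7 and the two hydroxyls flanking the acylated carbon are equivalent. The selectivity needed is chromone over 4-arylcoumarin: without acid the electron-rich, ortho-substituted aryl ketone is not activated for Pechmann-type attack by the ring carbon, the α-prenyl group shields it further, and the ketene pathway delivers the ester carbon to carbon. The benzyl ethers are inert to the neutral melt and keep the 2'-oxygen from lactonising onto the ester or the ketene.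

Step 5
Reactants: 10 2-[2,4-bis(benzyloxy)phenyl]-5,7-dihydroxy-3-(3-methylbut-2-enyl)chromen-4-one
Product: 11 Albanin A, 2-(2,4-dihydroxyphenyl)-5,7-dihydroxy-3-(3-methylbut-2-enyl)chromen-4-one
Conditions: Pd/C (10 wt % Pd), 1,4-cyclohexadiene (10 equiv), EtOH–EtOAc, 25 °C
Reagents that add atoms: none
Why: Catalytic transfer hydrogenolysis of aryl benzyl ethers; benzylic C–O cleavage is among the fastest reactions on palladium, whereas an unconjugated trisubstituted alkene is among the slowest to be saturated, and a hydrogen donor in place of H2 gas keeps the hydride supply low. The tetrasubstituted C2=C3 bond of the vinylogous ester is not reduced under these conditions.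

## Compound list

1 | 2',4'-dihydroxyacetophenone | CC(=O)c1ccc(O)cc1O | starting material
2 | 1-[2,4-bis(benzyloxy)phenyl]ethanone | CC(=O)c1ccc(OCc2ccccc2)cc1OCc1ccccc1 | intermediate
3 | diethyl carbonate | CCOC(=O)OCC | starting material
4 | ethyl 3-[2,4-bis(benzyloxy)phenyl]-3-oxopropanoate | CCOC(=O)CC(=O)c1ccc(OCc2ccccc2)cc1OCc1ccccc1 | intermediate
5 | prenyl bromide (1-bromo-3-methylbut-2-ene) | CC(C)=CCBr | starting material
6 | ethyl 2-[2,4-bis(benzyloxy)benzoyl]-5-methylhex-4-enoate (racemic) | CCOC(=O)C(CC=C(C)C)C(=O)c1ccc(OCc2ccccc2)cc1OCc1ccccc1 | intermediate
7 | phloroglucinol (benzene-1,3,5-triol) | Oc1cc(O)cc(O)c1 | starting material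
8 | 2-[2,4-bis(benzyloxy)benzoyl]-5-methylhexa-1,4-dien-1-one (acylketene) | CC(C)=CCC(=C=O)C(=O)c1ccc(OCc2ccccc2)cc1OCc1ccccc1 | intermediate (not isolated)
9 | 1-[2,4-bis(benzyloxy)phenyl]-2-(3-methylbut-2-enyl)-3-(2,4,6-trihydroxyphenyl)propane-1,3-dione (racemic) | CC(C)=CCC(C(=O)c1ccc(OCc2ccccc2)cc1OCc1ccccc1)C(=O)c1c(O)cc(O)cc1O | intermediate (not isolated)
10 | 2-[2,4-bis(benzyloxy)phenyl]-5,7-dihydroxy-3-(3-methylbut-2-enyl)chromen-4-one | CC(C)=CCc1c(-c2ccc(OCc3ccccc3)cc2OCc2ccccc2)oc2cc(O)cc(O)c2c1=O | intermediate
11 | Albanin A, 2-(2,4-dihydroxyphenyl)-5,7-dihydroxy-3-(3-methylbut-2-enyl)chromen-4-one | CC(C)=CCc1c(-c2ccc(O)cc2O)oc2cc(O)cc(O)c2c1=O | target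

## Step count and risks

Total step count: 5. Longest linear sequence: 5 steps (1 → 2 → 4 → 6 → 10 → 11); phloroglucinol 7 enters at step 4.

**Step 4 (key step).**
- *Most likely failure.* Slow ketene formation from the α-branched ester leads to incomplete conversion and charring. In addition, the hot phenolic melt can act as an acid on the trisubstituted alkene, adding a phenolic O–H or ring C–H across it or shifting the double bond. Transfer of a benzyl group to the very nucleophilic phloroglucinol is a lesser concern.
- *Fallback.* The acid-sensitive alkene is kept out of the melt and the prenyl terminus is made afterwards. Setting out from 4, alkylation with allyl bromide (K2CO3, acetone, reflux) would give ethyl 2-[2,4-bis(benzyloxy)benzoyl]pent-4-enoate F1. The same melt condensation with 7 would give 3-allyl-2-[2,4-bis(benzyloxy)phenyl]-5,7-dihydroxychromen-4-one F2; a monosubstituted alkene is far harder to protonate and the α-substituent is smaller. Olefin cross-metathesis of F2 with excess 2-methylbut-2-ene (second-generation Grubbs catalyst, CH2Cl2, 40 °C) would then convert allyl into prenyl. The fallback comes back to the route at 10.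

**Step 5.**
- *Most likely failure.* Once the benzyl ethers are consumed, palladium hydride can saturate the prenyl double bond or move it into conjugation. Pushing the hindered 2'-O-benzyl group to completion makes this worse.
- *Fallback.* The reductive cleavage is replaced by nucleophilic dealkylation. Setting out from 10, sodium ethanethiolate (excess) in DMF at about 110 °C attacks the benzylic carbons by SN2 and releases the phenoxides. Neither hydride nor acid is present, so the alkene is not at risk. Aqueous acidic work-up comes back to the route at 11. This fallback makes no compound outside the compound list (F0).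

**Step 3.**
- *Most likely failure.* Carbonate can still deprotonate the product, leading to a second alkylation, and the ambident enolate can be alkylated at oxygen.
- *Fallback.* The SN2 alkylation is replaced by Tsuji–Trost allylation. Setting out from 4, its sodium enolate (NaH, 1 equiv, THF) is treated with prenyl acetate and catalytic Pd(PPh3)4 (zerovalent palladium) at 50 °C. The soft enolate attacks the unsubstituted terminus of the 1,1-dimethylallyl palladium complex, giving the linear prenyl product. Any O-allylated material is itself an allylic electrophile and is re-ionised by the catalyst, so the reaction converges on the C-alkylated ester. The fallback comes back to the route at 6 and makes no compound outside the compound list (F0).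

## Further compounds

F0 | step 3 | none | none
F1 | step 4 | ethyl 2-[2,4-bis(benzyloxy)benzoyl]pent-4-enoate (racemic) | CCOC(=O)C(CC=C)C(=O)c1ccc(OCc2ccccc2)cc1OCc1ccccc1
F2 | step 4 | 3-allyl-2-[2,4-bis(benzyloxy)phenyl]-5,7-dihydroxychromen-4-one | C=CCc1c(-c2ccc(OCc3ccccc3)cc2OCc2ccccc2)oc2cc(O)cc(O)c2c1=O
F0 | step 5 | none | none
A1 | alternative 1 | 2-[2,4-bis(methoxymethoxy)phenyl]-3-(3-methylbut-2-enyl)-5-(phenylsulfinyl)pyran-4-one | CC(C)=CCc1c(-c2ccc(OCOC)cc2OCOC)occ(S(=O)c2ccccc2)c1=O
A2 | alternative 1 | 1-methoxy-1,3-bis(trimethylsilyloxy)buta-1,3-diene | COC(O[Si](C)(C)C)=CC(=C)O[Si](C)(C)C
A3 | alternative 1 | 2-[2,4-bis(methoxymethoxy)phenyl]-5,7-dihydroxy-3-(3-methylbut-2-enyl)chromen-4-one | CC(C)=CCc1c(-c2ccc(OCOC)cc2OCOC)oc2cc(O)cc(O)c2c1=O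
A4 | alternative 2 | (E)-4-[5,7-bis(methoxymethoxy)-3-(3-methylbut-2-enyl)-4-oxochromen-2-yl]-1-diazobut-3-en-2-one | CC(C)=CCc1c(/C=C/C(=O)C=[N+]=[N-])oc2cc(OCOC)cc(OCOC)c2c1=O
A5 | alternative 2 | (triisopropylsilyloxy)ethyne | C#CO[Si](C(C)C)(C(C)C)C(C)C
A6 | alternative 2 | 2-[2-hydroxy-4-(triisopropylsilyloxy)phenyl]-5,7-bis(methoxymethoxy)-3-(3-methylbut-2-enyl)chromen-4-one | CC(C)=CCc1c(-c2ccc(O[Si](C(C)C)(C(C)C)C(C)C)cc2O)oc2cc(OCOC)cc(OCOC)c2c1=O
A7 | alternative 3 | 1-[2,4-bis(methoxymethoxy)phenyl]-5-methylhex-4-en-1-one | CC(C)=CCCC(=O)c1ccc(OCOC)cc1OCOC
A8 | alternative 3 | 2,4,6-trifluorobenzoyl chloride | O=C(Cl)c1c(F)cc(F)cc1F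
A9 | alternative 3 | 2-[2,4-bis(methoxymethoxy)phenyl]-5,7-difluoro-3-(3-methylbut-2-enyl)chromen-4-one | CC(C)=CCc1c(-c2ccc(OCOC)cc2OCOC)oc2cc(F)cc(F)c2c1=O
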